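All runs come from a simulation for an exercise.

| flask | first end groups | second end groups | remark | time |
|---|---|---|---|---|
| noon | 0.050 M | 1 equiv | run made earlier |  |
| spring | 0.070 M | 1 equiv | run made earlier |  |
| dusk | 0.11 M | 1 equiv | run made earlier |  |
| west | 0.050 M | 1.00 equiv (fed, over 15 min) | all else is in the flask from the start; the feed brings no volume worth counting | 40 min |
| south | 0.050 M | 1.00 equiv | everything together at the start | 40 min |
| south-east | 0.050 M (in portions, 5, over 15 min) | 1.00 equiv | first portion at the start, last at 15 min | 40 min |
| east | 0.050 M (fed, over 15 min) | 1.00 equiv | all else is in the flask from the start; the feed brings no volume worth counting | 40 min |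

| run | time / min | links / % |
|---|---|---|
| noon | 3.00 | 39.7 |
| noon | 5.00 | 52.4 |
| noon | 8.00 | 63.2 |
| noon | 15.0 | 73.4 |
| noon | 25.0 | 78.4 |
| noon | 40.0 | 81.3 |
| spring | 6.00 | 63.8 |
| spring | 12.0 | 75.7 |
| spring | 20.0 | 81.9 |
| spring | 25.0 | 83.8 |
| spring | 30.0 | 84.6 |
| spring | 40.0 | 85.8 |
| dusk | 2.50 | 55.5 |
| dusk | 8.00 | 78.1 |
| dusk | 15.0 | 85.1 |
| dusk | 20.0 | 86.6 |
| dusk | 30.0 | 88.5 |
| dusk | 40.0 | 89.7 |

(scatter of a reading: 0.3 percentage points)



- the flask that comes out highest in amount of links, in percent of the first end groups charged, or "all alike" when all lie within 1.5 percentage points (west / south / south-east / east / all alike)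
- links at the end, in percent of the first end groups charged, west
- links at the end, in percent of the first end groups charged, south
- links at the end, in percent of the first end groups charged, south-east
- links at the end, in percent of the first end groups charged, east

A first end group charged stands at any moment in one of three entries, left, in links or gone elsewhere, and the entries sum to 100 per cent of the charge. I kept the books on first end groups, using noon, the run with the recipe of south, where second end groups stood at 1 equiv. I worked with f, the fraction left. If the ends only pair, second-order, the reciprocal of f climbs in a straight line, and 39.7% links at 3.00 min gave a slope of 0.219 min⁻¹. That line put the entry left at 40.0 min near 10.2%, so with links read at 81.3% the entry gone elsewhere came near 8.47%, a first leak of 0.00816 min⁻¹. But a leak removes ends too, so I ran the reciprocal of f with both terms, which lowered my entry left to 8.50% and closed my books with 10.2% gone elsewhere. Dividing that entry by the area under f gave 0.0105 min⁻¹, my leak constant, the share of waiting end groups lost per minute to a path that makes no links.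

A steady feed over 15 min delays the pairing by about 7.50 min, so for west and east I put f near 10.1%, with 9.31% leaked during pairing. If the fed end is the one that leaks, the books close at 80.6% links. If the waiting end leaks, it outnumbers the fed end by about 0.5 of its charge on average through the feed, which costs 7.85% more and closes the books at 72.7%. South, repeating noon, I put at 81.3%, more than either case. South-east, in 5 portions, I expected near that range.

The forecast named south highest, with 75.5% for west, 81.3% for south, 76.5% for south-east and 75.5% for east. Its batch runs, it wrote, “cannot show which end dies”, so it gave west and east one midpoint where I kept two cases.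

The flasks gave west 72.7%, south 81.9%, south-east 80.2% and east 80.3%, so south came highest, 1.6 percentage points ahead of east.

    first end groups + second end groups → links (k = 4.68 M⁻¹ min⁻¹)
    first end groups + second end groups → rings, rate k2*[first end groups] as long as [second end groups] is above zero (k = 0.0110 min⁻¹)
    links → over-reaction product (k = 1.92 × 10⁻⁴ min⁻¹)

West ended 9.2 points below south, and with the path to rings taken away that gap shrank to 2.4 points, so that path accounts for 6.8 points of it. The leak constant, times the mean [first end groups] of 0.0360 M in west over 15 min, per charge of 0.050 M, gives 11.3%, and rings in west then stood at 11.9%. In east, with a mean [first end groups] of 0.0120 M, it gives 3.78%, and rings in east stood at 3.95%.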